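**Plan**

- Ring labels: A = phenol ring whose ether oxygen is para to its CH2; B = 1,3-linked ring; C = 1,4-linked ring; D = phenol ring whose OH is para to its CH2.
- Enabling feature: in ring A the OH carbon is the neighbour of the carbon bearing the O–ring B bond. A nitro group on that carbon activates an adjacent C–F bond towards the ring-B oxygen and is later converted into that OH.
- Cuts, in retrosynthetic order: ring-D O–CH3; ring-A C–OH (back to NH2, then NO2); the ring-A C–O(ring B) aryl ether, which opens the 20-membered ring; the A–D CH2–CH2 bridge and the B–C CH2–CH2 bridge (each a Wittig C=C plus saturation); the ring-D O–C(ring C) aryl ether.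
- Forward order: D–O–C ether, ring B attached, ring A attached, ring-B phenol unmasked, macrocycle closed by fluoride displacement, NO2 → NH2 → OH, demethylation.
- Stereochemistry: the target has no stereocentre, and both alkene E/Z mixtures are erased by saturation.

Key step: step 9

Assumption: the target contains no stereocentre, and the 20-membered ring is taken to be too mobile for a stable axis or plane of chirality, so the compound is a single achiral species and no stereocontrol is needed.

**Step 1**
Reactants: 1 3-hydroxy-4-methoxybenzyl alcohol; 2 4-fluorobenzaldehyde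
Product: 4 4-[5-(hydroxymethyl)-2-methoxyphenoxy]benzaldehyde, via potassium 5-(hydroxymethyl)-2-methoxyphenoxide 3 (not isolated)
Conditions: K2CO3, DMF, 120 °C
Reagents that add atoms: none
Why: Carbonate deprotonates only the phenol, and the phenoxide displaces the fluoride para to the formyl group through a Meisenheimer intermediate (nucleophilic aromatic substitution), which joins rings D and C and leaves one aldehyde and one benzylic alcohol as differentiated handles.

**Step 2**
Reactants: 5 3-(benzyloxy)benzyl alcohol
Product: 6 [3-(benzyloxy)benzyl]triphenylphosphonium bromide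
Conditions: PPh3·HBr, MeCN, reflux
Reagents that add atoms: triphenylphosphine hydrobromide, Br.P(c1ccccc1)(c1ccccc1)c1ccccc1
Why: Triphenylphosphine hydrobromide turns a benzylic alcohol directly into the benzylphosphonium bromide by acid-assisted substitution (phosphonium salt formation), and the aryl benzyl ether tolerates this weak acid.

**Step 3**
Reactants: 4 4-[5-(hydroxymethyl)-2-methoxyphenoxy]benzaldehyde; 6 [3-(benzyloxy)benzyl]triphenylphosphonium bromide
Product: 8 (E/Z)-[3-(4-{2-[3-(benzyloxy)phenyl]ethenyl}phenoxy)-4-methoxyphenyl]methanol, via [3-(benzyloxy)benzylidene]triphenylphosphorane 7 (not isolated)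
Conditions: K2CO3, 18-crown-6 (cat.), CH2Cl2, reflux
Reagents that add atoms: none
Why: Carbonate with crown ether generates the semi-stabilised ylide, which condenses with the aryl aldehyde (Wittig olefination under solid–liquid phase-transfer conditions); the free benzylic alcohol is not deprotonated and the E/Z mixture is of no consequence because the alkene is saturated next.

**Step 4**
Reactants: 8 (E/Z)-[3-(4-{2-[3-(benzyloxy)phenyl]ethenyl}phenoxy)-4-methoxyphenyl]methanol
Product: 9 [3-(4-{2-[3-(benzyloxy)phenyl]ethyl}phenoxy)-4-methoxyphenyl]methanol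
Conditions: TsNHNH2 (excess, in portions), NaOAc, DME/H2O, reflux
Reagents that add atoms: none
Why: Diimide released by thermal fragmentation of the sulfonyl hydrazide transfers two hydrogens to the stilbene C=C in a concerted syn fashion (diimide reduction) and cannot hydrogenolyse the aryl benzyl ether or the benzylic alcohol, which hydrogen over palladium would endanger.

**Step 5**
Reactants: 9 [3-(4-{2-[3-(benzyloxy)phenyl]ethyl}phenoxy)-4-methoxyphenyl]methanol
Product: 10 [3-(4-{2-[3-(benzyloxy)phenyl]ethyl}phenoxy)-4-methoxybenzyl]triphenylphosphonium bromide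
Conditions: PPh3·HBr, MeCN, reflux
Reagents that add atoms: triphenylphosphine hydrobromide, Br.P(c1ccccc1)(c1ccccc1)c1ccccc1
Why: The benzylic alcohol para to the methoxy group ionises readily under the weakly acidic conditions and is captured by triphenylphosphine (phosphonium salt formation), while the benzyl ether and both diaryl ether bonds are stable.

**Step 6**
Reactants: 10 [3-(4-{2-[3-(benzyloxy)phenyl]ethyl}phenoxy)-4-methoxybenzyl]triphenylphosphonium bromide; 11 4-fluoro-3-nitrobenzaldehyde
Product: 13 1-(benzyloxy)-3-[2-(4-{5-[(E/Z)-2-(4-fluoro-3-nitrophenyl)ethenyl]-2-methoxyphenoxy}phenyl)ethyl]benzene, via ring-D benzylidene triphenylphosphorane 12 (not isolated)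
Conditions: K2CO3, 18-crown-6 (cat.), CH2Cl2, rt to reflux
Reagents that add atoms: none
Why: The semi-stabilised ylide formed under mild, non-nucleophilic carbonate conditions adds to the strongly electrophilic aldehyde much faster than anything present can attack the nitro-activated C–F bond (Wittig olefination).

**Step 7**
Reactants: 13 1-(benzyloxy)-3-[2-(4-{5-[(E/Z)-2-(4-fluoro-3-nitrophenyl)ethenyl]-2-methoxyphenoxy}phenyl)ethyl]benzene
Product: 14 1-(benzyloxy)-3-[2-(4-{5-[2-(4-fluoro-3-nitrophenyl)ethyl]-2-methoxyphenoxy}phenyl)ethyl]benzene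
Conditions: KO2CN=NCO2K (excess, in portions), AcOH, THF/MeOH, rt to 40 °C
Reagents that add atoms: none
Why: Diimide set free from the azodicarboxylate by acetic acid saturates the non-polar stilbene C=C through a cyclic transition state (diimide reduction) and leaves the nitro group and the benzyl ether untouched, while the acidic, non-nucleophilic medium spares the activated aryl fluoride.

**Step 8**
Reactants: 14 1-(benzyloxy)-3-[2-(4-{5-[2-(4-fluoro-3-nitrophenyl)ethyl]-2-methoxyphenoxy}phenyl)ethyl]benzene
Product: 15 3-[2-(4-{5-[2-(4-fluoro-3-nitrophenyl)ethyl]-2-methoxyphenoxy}phenyl)ethyl]phenol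
Conditions: BCl3, pentamethylbenzene, CH2Cl2, –78 °C; MeOH quench, non-basic work-up
Reagents that add atoms: none
Why: Boron trichloride activates the benzylic ether oxygen and pentamethylbenzene captures the benzyl cation (Lewis-acid debenzylation with a cation scavenger), which at –78 °C spares the methyl ether, the nitro group and the aryl fluoride.

**Step 9**
Reactants: 15 3-[2-(4-{5-[2-(4-fluoro-3-nitrophenyl)ethyl]-2-methoxyphenoxy}phenyl)ethyl]phenol
Product: 17 nitro macrocycle (20-membered bis(bibenzyl) diether; ring A carries NO2 ortho to the new C–O bond; ring D carries OMe), via ring-B potassium phenoxide 16 (not isolated)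
Conditions: K2CO3 (excess), DMF, slow addition of 15 to about 0.002 M, rt to 40 °C
Reagents that add atoms: none
Why: Carbonate converts the only free phenol (ring B) into its phenoxide, whose oxygen adds to the fluorine-bearing carbon of ring A to give a Meisenheimer complex stabilised by the ortho nitro group, and loss of fluoride restores aromaticity (addition–elimination SNAr). The closest known reaction type is the intramolecular SNAr cycloetherification of ortho-nitro aryl fluorides by phenoxides used to make macrocyclic diaryl ethers. The one ring formed, the 20-membered macrocycle, closes end-to-end by aryl C–O bond formation between the ring-B oxygen and the ring-A carbon para to the CH2CH2 bridge, and the two saturated bridges give the chain enough flexibility to reach that geometry without strain. No stereocentre is created. The step needs chemoselectivity and ring closure over oligomerisation: ring A holds the only activated C–F bond and ring B the only free phenol (ring D is masked as its methyl ether), and slow addition at high dilution keeps intermolecular substitution down.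

**Step 10**
Reactants: 17 nitro macrocycle
Product: 18 amino macrocycle (ring A carries NH2 ortho to the O–ring B bond; ring D carries OMe)
Conditions: H2 (1 atm), 10% Pd/C, EtOAc/MeOH, rt
Reagents that add atoms: none
Why: Catalytic hydrogenation reduces the aryl nitro group to the aniline (nitro reduction), and the macrocycle now holds no benzyl ether, halide or alkene that hydrogenolysis could touch.

**Step 11**
Reactants: 18 amino macrocycle
Product: 20 ring-A phenol macrocycle (ring D still OMe), via arenediazonium tetrafluoroborate 19 (not isolated)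
Conditions: NaNO2, aq HBF4, THF/H2O, 0 °C; then Cu(NO3)2·3H2O (large excess), Cu2O, H2O, rt
Reagents that add atoms: water, O
Why: Diazotisation gives the arenediazonium salt, which copper(I) reduces to an aryl radical that copper(II) aquo species trap as the phenol at room temperature (copper-mediated hydroxydediazoniation), faster than the side reactions of thermal hydrolysis.

**Step 12**
Reactants: 20 ring-A phenol macrocycle
Product: 21 CNP0329842.0, the target macrocyclic bis(bibenzyl) diether diphenol
Conditions: BBr3, CH2Cl2, –78 °C to 0 °C; aqueous work-up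
Reagents that add atoms: none
Why: Boron tribromide complexes the aryl methyl ether oxygen and bromide attacks the methyl group (Lewis-acid ether cleavage), a reaction under which diaryl ether bonds are not cleaved.

**Compound list**

1 | 3-hydroxy-4-methoxybenzyl alcohol | OCc1ccc(OC)c(O)c1 | starting material
2 | 4-fluorobenzaldehyde | O=Cc1ccc(F)cc1 | starting material
3 | potassium 5-(hydroxymethyl)-2-methoxyphenoxide (formed in situ) | [K+].[O-]c1cc(CO)ccc1OC | intermediate
4 | 4-[5-(hydroxymethyl)-2-methoxyphenoxy]benzaldehyde | O=Cc1ccc(Oc2cc(CO)ccc2OC)cc1 | intermediate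
5 | 3-(benzyloxy)benzyl alcohol | OCc1cccc(OCc2ccccc2)c1 | starting material
6 | [3-(benzyloxy)benzyl]triphenylphosphonium bromide | [Br-].c1ccccc1[P+](c1ccccc1)(c1ccccc1)Cc1cccc(OCc2ccccc2)c1 | intermediate
7 | [3-(benzyloxy)benzylidene]triphenylphosphorane (ylide, formed in situ) | c1ccccc1P(c1ccccc1)(c1ccccc1)=Cc1cccc(OCc2ccccc2)c1 | intermediate
8 | (E/Z)-[3-(4-{2-[3-(benzyloxy)phenyl]ethenyl}phenoxy)-4-methoxyphenyl]methanol (isomer mixture) | OCc1ccc(OC)c(Oc2ccc(C=Cc3cccc(OCc4ccccc4)c3)cc2)c1 | intermediate
9 | [3-(4-{2-[3-(benzyloxy)phenyl]ethyl}phenoxy)-4-methoxyphenyl]methanol | OCc1ccc(OC)c(Oc2ccc(CCc3cccc(OCc4ccccc4)c3)cc2)c1 | intermediate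
10 | [3-(4-{2-[3-(benzyloxy)phenyl]ethyl}phenoxy)-4-methoxybenzyl]triphenylphosphonium bromide | [Br-].c1ccccc1[P+](c1ccccc1)(c1ccccc1)Cc1ccc(OC)c(Oc2ccc(CCc3cccc(OCc4ccccc4)c3)cc2)c1 | intermediate
11 | 4-fluoro-3-nitrobenzaldehyde | O=Cc1ccc(F)c([N+](=O)[O-])c1 | starting material
12 | [3-(4-{2-[3-(benzyloxy)phenyl]ethyl}phenoxy)-4-methoxybenzylidene]triphenylphosphorane (ylide, formed in situ) | c1ccccc1P(c1ccccc1)(c1ccccc1)=Cc1ccc(OC)c(Oc2ccc(CCc3cccc(OCc4ccccc4)c3)cc2)c1 | intermediate
13 | 1-(benzyloxy)-3-[2-(4-{5-[(E/Z)-2-(4-fluoro-3-nitrophenyl)ethenyl]-2-methoxyphenoxy}phenyl)ethyl]benzene (isomer mixture) | [O-][N+](=O)c1cc(C=Cc2ccc(OC)c(Oc3ccc(CCc4cccc(OCc5ccccc5)c4)cc3)c2)ccc1F | intermediate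
14 | 1-(benzyloxy)-3-[2-(4-{5-[2-(4-fluoro-3-nitrophenyl)ethyl]-2-methoxyphenoxy}phenyl)ethyl]benzene | [O-][N+](=O)c1cc(CCc2ccc(OC)c(Oc3ccc(CCc4cccc(OCc5ccccc5)c4)cc3)c2)ccc1F | intermediate
15 | 3-[2-(4-{5-[2-(4-fluoro-3-nitrophenyl)ethyl]-2-methoxyphenoxy}phenyl)ethyl]phenol (seco fluoronitroarene phenol) | [O-][N+](=O)c1cc(CCc2ccc(OC)c(Oc3ccc(CCc4cccc(O)c4)cc3)c2)ccc1F | intermediate
16 | potassium 3-[2-(4-{5-[2-(4-fluoro-3-nitrophenyl)ethyl]-2-methoxyphenoxy}phenyl)ethyl]phenoxide (formed in situ) | [K+].[O-]c1cccc(CCc2ccc(Oc3cc(CCc4ccc(F)c([N+](=O)[O-])c4)ccc3OC)cc2)c1 | intermediate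
17 | nitro macrocycle: 20-membered ring A–O–B–CH2CH2–C–O–D–CH2CH2, ring A with NO2 ortho to the O–ring B bond, ring D with OMe ortho to the O–ring C bond | [O-][N+](=O)c1cc2ccc1Oc1cccc(c1)CCc1ccc(cc1)Oc1cc(ccc1OC)CC2 | intermediate
18 | amino macrocycle: as 17 with NH2 in place of NO2 | Nc1cc2ccc1Oc1cccc(c1)CCc1ccc(cc1)Oc1cc(ccc1OC)CC2 | intermediate
19 | macrocyclic arenediazonium tetrafluoroborate: as 18 with N2+ in place of NH2 (formed in situ) | N#[N+]c1cc2ccc1Oc1cccc(c1)CCc1ccc(cc1)Oc1cc(ccc1OC)CC2.F[B-](F)(F)F | intermediate
20 | ring-A phenol macrocycle: as 17 with OH in place of NO2, ring D still OMe | Oc1cc2ccc1Oc1cccc(c1)CCc1ccc(cc1)Oc1cc(ccc1OC)CC2 | intermediate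
21 | CNP0329842.0: macrocyclic bis(bibenzyl) diether with OH on ring A ortho to the O–ring B bond and OH on ring D ortho to the O–ring C bond | Oc1cc2ccc1Oc1cccc(c1)CCc1ccc(cc1)Oc1cc(ccc1O)CC2 | target

**Step count**

Total: 12 steps. Longest linear sequence: 11 steps (steps 1 and 3 to 12, from compound 1); step 2 supplies the ring-B phosphonium salt.

**Steps most likely to fail**

Step 9. Intermolecular substitution could outrun closure of the 20-membered ring and give dimers and oligomers, or adventitious hydroxide could hydrolyse the activated fluoride. The fallback forms the A–O–B ether intermolecularly and closes the ring at the A–D bridge instead. It sets out from 8. Hydrogenation over Pd/C in neutral ethyl acetate, stopped once the alkene and the benzyl ether are consumed, should give 3-{2-[4-(5-(hydroxymethyl)-2-methoxyphenoxy)phenyl]ethyl}phenol F1. K2CO3 in DMF at room temperature should join its phenol to 11 by intermolecular SNAr to give 4-[3-(2-{4-[5-(hydroxymethyl)-2-methoxyphenoxy]phenyl}ethyl)phenoxy]-3-nitrobenzaldehyde F2. PPh3·HBr in refluxing MeCN should convert the benzylic alcohol into the formyl-bearing benzyltriphenylphosphonium bromide F3. K2CO3 and 18-crown-6 in CH2Cl2 under high dilution should close the ring by intramolecular Wittig olefination to the macrocyclic (E/Z)-nitrostilbene F4. Diimide (TsNHNH2, NaOAc) should then saturate the alkene, and the fallback comes back to the route at 17.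

Step 7. The short-lived diimide may leave the stilbene partly unreduced, and long reaction times expose the activated fluoride to substitution by nucleophiles in the medium. The fallback builds the saturated A–D bridge directly by sp3–sp2 coupling and sets out from 9. MnO2 in CH2Cl2 should oxidise the benzylic alcohol to 3-(4-{2-[3-(benzyloxy)phenyl]ethyl}phenoxy)-4-methoxybenzaldehyde F5. Methylenetriphenylphosphorane (MePPh3Br, KOtBu, THF) should give the styrene 1-(benzyloxy)-3-{2-[4-(5-ethenyl-2-methoxyphenoxy)phenyl]ethyl}benzene F6. Hydroboration with 9-BBN in THF should give the B-alkyl-9-borabicyclononane F7. Without isolation, B-alkyl Suzuki–Miyaura coupling with commercial 4-bromo-1-fluoro-2-nitrobenzene (Pd(dppf)Cl2, K3PO4, THF/DMF, 50 °C) should deliver 14, where the fallback comes back to the route.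

Step 11. The diazonium ion or the derived aryl radical may be diverted into reduction to the arene, intramolecular arylation of ring B, or azo coupling, instead of being captured by water. The fallback replaces direct hydrolysis by a halide and palladium-catalysed hydroxylation, and sets out from 18. Non-aqueous Sandmeyer bromination (t-BuONO, CuBr2, MeCN), in which bromine transfer from copper(II) to the aryl radical is very fast, should give the macrocyclic aryl bromide F8. Palladium-catalysed hydroxylation (Pd2(dba)3, tBuXPhos, KOH, dioxane/H2O, 100 °C) should then give 20, where the fallback comes back to the route.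

**Further compounds**

F1 | step 9 | 3-{2-[4-(5-(hydroxymethyl)-2-methoxyphenoxy)phenyl]ethyl}phenol | OCc1ccc(OC)c(Oc2ccc(CCc3cccc(O)c3)cc2)c1
F2 | step 9 | 4-[3-(2-{4-[5-(hydroxymethyl)-2-methoxyphenoxy]phenyl}ethyl)phenoxy]-3-nitrobenzaldehyde | OCc1ccc(OC)c(Oc2ccc(CCc3cccc(Oc4ccc(C=O)cc4[N+](=O)[O-])c3)cc2)c1
F3 | step 9 | {3-[4-(2-{3-[4-formyl-2-nitrophenoxy]phenyl}ethyl)phenoxy]-4-methoxybenzyl}triphenylphosphonium bromide | [Br-].O=Cc1ccc(Oc2cccc(CCc3ccc(Oc4cc(C[P+](c5ccccc5)(c5ccccc5)c5ccccc5)ccc4OC)cc3)c2)c([N+](=O)[O-])c1
F4 | step 9 | macrocyclic (E/Z)-nitrostilbene: as 17 with CH=CH in place of the A–D CH2CH2 bridge | [O-][N+](=O)c1cc2ccc1Oc1cccc(c1)CCc1ccc(cc1)Oc1cc(ccc1OC)C=C2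
F5 | step 7 | 3-(4-{2-[3-(benzyloxy)phenyl]ethyl}phenoxy)-4-methoxybenzaldehyde | O=Cc1ccc(OC)c(Oc2ccc(CCc3cccc(OCc4ccccc4)c3)cc2)c1
F6 | step 7 | 1-(benzyloxy)-3-{2-[4-(5-ethenyl-2-methoxyphenoxy)phenyl]ethyl}benzene | C=Cc1ccc(OC)c(Oc2ccc(CCc3cccc(OCc4ccccc4)c3)cc2)c1
F7 | step 7 | 9-{2-[3-(4-{2-[3-(benzyloxy)phenyl]ethyl}phenoxy)-4-methoxyphenyl]ethyl}-9-borabicyclo[3.3.1]nonane | COc1ccc(CCB2C3CCCC2CCC3)cc1Oc1ccc(CCc2cccc(OCc3ccccc3)c2)cc1
F8 | step 11 | macrocyclic aryl bromide: as 18 with Br in place of NH2 | Brc1cc2ccc1Oc1cccc(c1)CCc1ccc(cc1)Oc1cc(ccc1OC)CC2
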